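**Retrosynthetic overview**

1. Numbering used below (drimane type): ring A = C-1 to C-5 plus C-10; ring B = C-5 to C-10; C-11 = the OCH2 carbon on C-9; C-12 = the exocyclic CH2 on C-8. Enabling feature: ring B holds a skipped diene (C-5=C-6 and C-8=C-12 across C-7). Moving the exocyclic alkene into the ring as a C-8=C-9 allylsilane makes ring B a cyclohexa-1,4-diene, the signature of an alkyne + 1,3-diene [4+2]. Because the ring-fusion bond C-5–C-10 belongs to both rings, one intramolecular cycloaddition closes rings A and B together.
2. Late disconnections: C-3 ester (carbodiimide esterification), C-11–O aryl ether (Mitsunobu with umbelliferone), C-3 carbinol (hydride reduction of the ketone), C-9–C-11 with transposition to C-8=C-12 (Hosomi–Sakurai reaction with formaldehyde).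
3. Key disconnection: C-5–C-10 and C-6–C-7 of the bicyclic allylsilane ketone lead back to an achiral, acyclic dienynone. A chiral rhodium catalyst sets quaternary C-10, and C-9 and C-3 are relayed from it.
4. The dienynone comes from pent-4-yn-1-ol (C-1 to C-3, C-9, C-10), Me3Al (methyl on C-10), (2-bromoallyl)trimethylsilane (C-7, C-8, C-12) and 3-chloro-3-methylbut-1-yne (C-4 to C-6 and the gem-dimethyl group).
5. Ring order: rings A and B form together in step 5; no protecting group is used.

Key step: step 5

Remark: the sense of induction of the ligand in step 5 cannot be predicted with certainty; the antipode that gives the (R) configuration at C-10 is to be used.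

**Route**

Step 1
Reactants: 1 pent-4-yn-1-ol; 2 (2-bromoprop-2-en-1-yl)trimethylsilane
Product: 4 (4E)-4-methyl-6-[(trimethylsilyl)methyl]hepta-4,6-dien-1-ol, via alkenylalane 3 (not isolated)
Conditions: Me3Al (3 equiv), Cp2ZrCl2 (0.25 equiv), CH2Cl2, 0 °C → rt; then 2, Pd(PPh3)4 (5 mol%), ZnCl2 (20 mol%), THF, rt; aq. potassium sodium tartrate
Reagents that add atoms: trimethylaluminium, C[Al](C)C
Why: Zirconium-catalysed syn carboalumination of the terminal alkyne (Negishi carboalumination) puts methyl on the internal carbon and aluminium on the terminus, which fixes the E geometry, and the alkenylalane is cross-coupled in the same flask with the vinyl bromide (Negishi coupling) with retention, the allylsilane being inert to both events.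

Step 2
Reactants: 4 (4E)-4-methyl-6-[(trimethylsilyl)methyl]hepta-4,6-dien-1-ol
Product: 5 (4E)-4-methyl-6-[(trimethylsilyl)methyl]hepta-4,6-dienal
Conditions: Dess–Martin periodinane, pyridine, CH2Cl2, 0 °C → rt
Reagents that add atoms: none
Why: Dess–Martin oxidation of a primary alcohol stops at the aldehyde under buffered conditions that should leave the 2-(silylmethyl)diene untouched.

Step 3
Reactants: 5 (4E)-4-methyl-6-[(trimethylsilyl)methyl]hepta-4,6-dienal; 6 3-chloro-3-methylbut-1-yne
Product: 8 rac-(7E)-3,3,7-trimethyl-9-[(trimethylsilyl)methyl]deca-7,9-dien-1-yn-4-ol, via allenylzinc chloride 7 (not isolated)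
Conditions: Zn dust (activated), LiCl, THF, 0 °C → rt; aq. NH4Cl
Reagents that add atoms: none
Why: Barbier-type propargylation, in which zinc inserts into the tertiary propargylic chloride and the allenylzinc adds to the aldehyde through a cyclic SE2' transition state at its dimethyl-substituted carbon, should give the homopropargylic alcohol with the quaternary gem-dimethyl carbon; the carbinol centre forms as a racemate and is erased in step 4.

Step 4
Reactants: 8 rac-(7E)-3,3,7-trimethyl-9-[(trimethylsilyl)methyl]deca-7,9-dien-1-yn-4-ol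
Product: 9 (7E)-3,3,7-trimethyl-9-[(trimethylsilyl)methyl]deca-7,9-dien-1-yn-4-one
Conditions: Dess–Martin periodinane, pyridine, CH2Cl2, rt
Reagents that add atoms: none
Why: Dess–Martin oxidation of the secondary alcohol gives a ketone with no hydrogen on its quaternary side, so the β,γ-alkynyl ketone cannot isomerise to an allenyl ketone.

Step 5
Reactants: 9 (7E)-3,3,7-trimethyl-9-[(trimethylsilyl)methyl]deca-7,9-dien-1-yn-4-one
Product: 11 (4aR)-1,1,4a-trimethyl-6-[(trimethylsilyl)methyl]-3,4,4a,7-tetrahydronaphthalen-2(1H)-one, via rhodacycle 10 (not isolated)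
Conditions: [Rh(C2H4)2Cl]2 (2.5 mol%), Me-DuPhos (5.5 mol%, the enantiomer that delivers (4aR)-11), AgSbF6 (5 mol%), ClCH2CH2Cl, 0.01 M, 25 → 60 °C
Reagents that add atoms: none
Why: Proposed new method: the cationic monovalent rhodium–diphosphine fragment binds the alkyne and the s-cis diene of 9, oxidative cyclisation joins C-5 to C-10 to give the trivalent rhodium σ-vinyl/π-allyl rhodacycle 10, and reductive elimination at the far allyl terminus forms C-6–C-7 and frees the catalyst, so that the alkyne ends as the C-5=C-6 alkene and the diene as the C-8=C-9 allylsilane. The closest known reaction type is the monovalent rhodium–chiral diphosphine (or chiral diene) catalysed enantioselective intramolecular [4+2] cycloaddition of dienynes with three-atom tethers, together with the racemic zerovalent nickel and monovalent rhodium versions that build angular-methyl hexahydronaphthalenes from all-carbon dienynes; new here is the combination of a four-carbon tether, a quaternary ring-fusion carbon and enantiocontrol. Ring A closes in the oxidative cyclisation as a six-membered ring, exo with respect to both the alkyne and the C-9=C-10 alkene, and ring B closes by C–C reductive elimination from the seven-membered rhodacycle, the overall result being a fused (type 1) intramolecular [4+2] adduct. The only new stereocentre, quaternary C-10, is set by the chiral ligand, which selects the enantioface of the trisubstituted diene terminus in the oxidative cyclisation; the tether of 9 is achiral, so no substrate bias has to be overridden, and the E geometry of C-9=C-10 keeps the tether on the outside of the s-cis diene. The step needs chemoselectivity for the intramolecular [4+2] over alkyne oligomerisation and [2+2+2] trimerisation, which the gem-dimethyl group next to the alkyne (shielding against intermolecular reaction, Thorpe–Ingold acceleration of closure), the 2-substituent of the diene (s-cis population) and high dilution should secure. The allylsilane should survive because no nucleophile or leaving group is present that could turn the π-allyl intermediate into a trimethylenemethane complex.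

Step 6
Reactants: 11 (4aR)-1,1,4a-trimethyl-6-[(trimethylsilyl)methyl]-3,4,4a,7-tetrahydronaphthalen-2(1H)-one
Product: 12 (4aR,5R)-5-(hydroxymethyl)-1,1,4a-trimethyl-6-methylidene-3,4,4a,5,6,7-hexahydronaphthalen-2(1H)-one
Conditions: (CH2O)n (1.1 equiv) premixed with Me2AlCl (1.5 equiv), CH2Cl2, 0 °C; then 11, −78 → −30 °C; aq. NaHCO3
Reagents that add atoms: formaldehyde (used as paraformaldehyde), C=O
Why: Hosomi–Sakurai reaction, in which aluminium-bound formaldehyde is attacked by C-9 of the allylsilane and loss of silicon from the β-silyl cation gives the exocyclic C-8=C-12 alkene; attack should come from the face anti to the pseudo-axial methyl on C-10, which sets C-9 as (R) with the CH2OH group trans to that methyl.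

Step 7
Reactants: 12 (4aR,5R)-5-(hydroxymethyl)-1,1,4a-trimethyl-6-methylidene-3,4,4a,5,6,7-hexahydronaphthalen-2(1H)-one
Product: 13 (2S,4aR,5R)-5-(hydroxymethyl)-1,1,4a-trimethyl-6-methylidene-1,2,3,4,4a,5,6,7-octahydronaphthalen-2-ol
Conditions: NaBH4, MeOH/THF, −20 → 0 °C
Reagents that add atoms: none
Why: Hydride reduction of a hindered cyclohexanone, in which borohydride attacks axially from the face opposite to the axial methyl groups on C-4 and C-10, should give the equatorial alcohol, that is the (S) configuration at C-3, cis to the methyl on C-10.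

Step 8
Reactants: 13 (2S,4aR,5R)-5-(hydroxymethyl)-1,1,4a-trimethyl-6-methylidene-1,2,3,4,4a,5,6,7-octahydronaphthalen-2-ol; 14 7-hydroxy-2H-chromen-2-one (umbelliferone)
Product: 15 7-{[(1R,6S,8aR)-6-hydroxy-5,5,8a-trimethyl-2-methylidene-1,2,3,5,6,7,8,8a-octahydronaphthalen-1-yl]methoxy}-2H-chromen-2-one
Conditions: PPh3, DIAD, THF, 0 → 40 °C
Reagents that add atoms: none
Why: Mitsunobu etherification, in which the acidic phenol displaces the activated primary alcohol at C-11, while the secondary alcohol flanked by the gem-dimethyl carbon is too hindered to be activated; no stereocentre is touched.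

Step 9
Reactants: 15 7-{[(1R,6S,8aR)-6-hydroxy-5,5,8a-trimethyl-2-methylidene-1,2,3,5,6,7,8,8a-octahydronaphthalen-1-yl]methoxy}-2H-chromen-2-one; 16 3-hydroxy-3-methylbutanoic acid
Product: 17 (2S,4aR,5R)-1,1,4a-trimethyl-6-methylidene-5-{[(2-oxo-2H-chromen-7-yl)oxy]methyl}-1,2,3,4,4a,5,6,7-octahydronaphthalen-2-yl 3-hydroxy-3-methylbutanoate (target)
Conditions: EDC·HCl, DMAP, CH2Cl2, rt
Reagents that add atoms: none
Why: Steglich-type esterification (carbodiimide/DMAP) acylates the secondary ring alcohol with retention at C-3, the tertiary hydroxyl of the acid being too hindered to compete as acyl acceptor.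

**Compound list**

1 | pent-4-yn-1-ol | C#CCCCO | starting material
2 | (2-bromoprop-2-en-1-yl)trimethylsilane | C=C(Br)C[Si](C)(C)C | starting material
3 | [(1E)-5-(dimethylalumanyloxy)-2-methylpent-1-en-1-yl]dimethylalumane (alkenylalane) | C[Al](C)OCCC/C(C)=C/[Al](C)C | intermediate
4 | (4E)-4-methyl-6-[(trimethylsilyl)methyl]hepta-4,6-dien-1-ol | OCCC/C(C)=C/C(=C)C[Si](C)(C)C | intermediate
5 | (4E)-4-methyl-6-[(trimethylsilyl)methyl]hepta-4,6-dienal | O=CCC/C(C)=C/C(=C)C[Si](C)(C)C | intermediate
6 | 3-chloro-3-methylbut-1-yne | C#CC(C)(C)Cl | starting material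
7 | (3-methylbuta-1,2-dien-1-yl)zinc chloride (allenylzinc chloride) | CC(C)=C=C[Zn]Cl | intermediate
8 | rac-(7E)-3,3,7-trimethyl-9-[(trimethylsilyl)methyl]deca-7,9-dien-1-yn-4-ol | C#CC(C)(C)C(O)CC/C(C)=C/C(=C)C[Si](C)(C)C | intermediate
9 | (7E)-3,3,7-trimethyl-9-[(trimethylsilyl)methyl]deca-7,9-dien-1-yn-4-one | C#CC(C)(C)C(=O)CC/C(C)=C/C(=C)C[Si](C)(C)C | intermediate
10 | seven-membered rhodacycle with Rh bonded to C-6 and C-7, drawn in its σ-allyl form, diphosphine ligand left out | C[Si](C)(C)CC1=C[C@@]2(C)CCC(=O)C(C)(C)C2=C[Rh]C1 | intermediate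
11 | (4aR)-1,1,4a-trimethyl-6-[(trimethylsilyl)methyl]-3,4,4a,7-tetrahydronaphthalen-2(1H)-one | C[Si](C)(C)CC1=C[C@@]2(C)CCC(=O)C(C)(C)C2=CC1 | intermediate
12 | (4aR,5R)-5-(hydroxymethyl)-1,1,4a-trimethyl-6-methylidene-3,4,4a,5,6,7-hexahydronaphthalen-2(1H)-one | C=C1CC=C2C(C)(C)C(=O)CC[C@]2(C)[C@@H]1CO | intermediate
13 | (2S,4aR,5R)-5-(hydroxymethyl)-1,1,4a-trimethyl-6-methylidene-1,2,3,4,4a,5,6,7-octahydronaphthalen-2-ol | C=C1CC=C2C(C)(C)[C@@H](O)CC[C@]2(C)[C@@H]1CO | intermediate
14 | 7-hydroxy-2H-chromen-2-one (umbelliferone) | Oc1ccc2ccc(=O)oc2c1 | starting material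
15 | 7-{[(1R,6S,8aR)-6-hydroxy-5,5,8a-trimethyl-2-methylidene-1,2,3,5,6,7,8,8a-octahydronaphthalen-1-yl]methoxy}-2H-chromen-2-one | C=C1CC=C2C(C)(C)[C@@H](O)CC[C@]2(C)[C@@H]1COc1ccc2ccc(=O)oc2c1 | intermediate
16 | 3-hydroxy-3-methylbutanoic acid | CC(C)(O)CC(=O)O | starting material
17 | (2S,4aR,5R)-1,1,4a-trimethyl-6-methylidene-5-{[(2-oxo-2H-chromen-7-yl)oxy]methyl}-1,2,3,4,4a,5,6,7-octahydronaphthalen-2-yl 3-hydroxy-3-methylbutanoate | C=C1CC=C2C(C)(C)[C@@H](OC(=O)CC(C)(C)O)CC[C@]2(C)[C@@H]1COc1ccc2ccc(=O)oc2c1 | target

**Step count**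

Total steps: 9. Longest linear sequence: 9 steps, from pent-4-yn-1-ol.

**Steps most likely to fail, with fallbacks**

Step 5 (proposed new method). Enantioface selection at the fully substituted diene terminus may be poor, or the oxidative cyclisation may be so slow that alkyne oligomerisation takes over. The fallback relays the configuration from a carbinol centre with known chemistry and sets out from ketone 9.
- Corey–Bakshi–Shibata reduction with the (R)-configured B-methyl oxazaborolidine and catecholborane in toluene at −78 °C should give (4S,7E)-3,3,7-trimethyl-9-[(trimethylsilyl)methyl]deca-7,9-dien-1-yn-4-ol F1. Catecholborane is chosen so that the alkyne and the diene are not hydroborated.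
- TBSOTf and 2,6-lutidine in CH2Cl2 give the silyl ether F2.
- Ni(cod)2 with tris(2-biphenylyl) phosphite in THF at room temperature (the known dienyne [4+2] under zerovalent nickel) should close both rings through a chair-like tether with the silyloxy group equatorial. This places the C-3 oxygen cis to the C-10 methyl and gives the bicyclic allylsilane F3.
- The Hosomi–Sakurai reaction under the conditions of step 6 gives the homoallylic alcohol F4.
- The Mitsunobu reaction with 14 under the conditions of step 8 gives the aryl ether F5.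
- Bu4NF in THF removes the silyl group, and the fallback comes back to the route at 15.

Step 6. Aluminium-bound formaldehyde may react on with the newly formed 1,1-disubstituted alkene (carbonyl-ene or Prins chain growth), or protodesilylation may outrun C–C bond formation. The fallback sets out from 11 and brings in C-11 as an alkoxymethyl cation, whose adduct is an ether that cannot react further.
- Benzyl chloromethyl ether with catalytic ZnBr2 in CH2Cl2 at −78 °C (Sakurai-type alkoxymethylation) should give (4aR,5R)-5-[(benzyloxy)methyl]-1,1,4a-trimethyl-6-methylidene-3,4,4a,5,6,7-hexahydronaphthalen-2(1H)-one F6.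
- Lithium in liquid NH3/THF with tert-butanol at −78 °C then cleaves the benzyl ether and reduces the ketone to the equatorial alcohol in one operation. The isolated alkenes are not touched.
- The fallback comes back to the route at diol 13, so it replaces steps 6 and 7.

Step 9. Activation of the β-hydroxy acid may end in self-acylation or in dehydration to the 3-methylbut-2-enoate before the hindered secondary alcohol is acylated. The fallback sets out from 15 and builds the side chain on the ester.
- Bromoacetyl bromide and pyridine in CH2Cl2 at 0 °C give the bromoacetate F7.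
- A Reformatsky reaction (activated Zn, acetone, THF, rt) adds the zinc enolate to acetone and comes back to the route at target 17.

**Further compounds**

F1 | step 5 | (4S,7E)-3,3,7-trimethyl-9-[(trimethylsilyl)methyl]deca-7,9-dien-1-yn-4-ol | C#CC(C)(C)[C@@H](O)CC/C(C)=C/C(=C)C[Si](C)(C)C
F2 | step 5 | tert-butyl(dimethyl){[(4S,7E)-3,3,7-trimethyl-9-[(trimethylsilyl)methyl]deca-7,9-dien-1-yn-4-yl]oxy}silane | C#CC(C)(C)[C@@H](O[Si](C)(C)C(C)(C)C)CC/C(C)=C/C(=C)C[Si](C)(C)C
F3 | step 5 | tert-butyl(dimethyl){[(2S,4aR)-1,1,4a-trimethyl-6-[(trimethylsilyl)methyl]-1,2,3,4,4a,7-hexahydronaphthalen-2-yl]oxy}silane | C[Si](C)(C)CC1=C[C@@]2(C)CC[C@H](O[Si](C)(C)C(C)(C)C)C(C)(C)C2=CC1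
F4 | step 5 | [(1R,6S,8aR)-6-{[tert-butyl(dimethyl)silyl]oxy}-5,5,8a-trimethyl-2-methylidene-1,2,3,5,6,7,8,8a-octahydronaphthalen-1-yl]methanol | C=C1CC=C2C(C)(C)[C@@H](O[Si](C)(C)C(C)(C)C)CC[C@]2(C)[C@@H]1CO
F5 | step 5 | 7-{[(1R,6S,8aR)-6-{[tert-butyl(dimethyl)silyl]oxy}-5,5,8a-trimethyl-2-methylidene-1,2,3,5,6,7,8,8a-octahydronaphthalen-1-yl]methoxy}-2H-chromen-2-one | C=C1CC=C2C(C)(C)[C@@H](O[Si](C)(C)C(C)(C)C)CC[C@]2(C)[C@@H]1COc1ccc2ccc(=O)oc2c1
F6 | step 6 | (4aR,5R)-5-[(benzyloxy)methyl]-1,1,4a-trimethyl-6-methylidene-3,4,4a,5,6,7-hexahydronaphthalen-2(1H)-one | C=C1CC=C2C(C)(C)C(=O)CC[C@]2(C)[C@@H]1COCc1ccccc1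
F7 | step 9 | (2S,4aR,5R)-1,1,4a-trimethyl-6-methylidene-5-{[(2-oxo-2H-chromen-7-yl)oxy]methyl}-1,2,3,4,4a,5,6,7-octahydronaphthalen-2-yl 2-bromoacetate | C=C1CC=C2C(C)(C)[C@@H](OC(=O)CBr)CC[C@]2(C)[C@@H]1COc1ccc2ccc(=O)oc2c1
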